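A direct plan would keep the outer rings as bought 2-bromo-4-methoxyphenyl units and build ring B last.
It would lithiate ethyl (E)-3-(2-bromo-4-methoxyphenoxy)acrylate A1 at its β-carbon and let two such anions acylate each other to a quinone, reduced to 2,5-bis(2-bromo-4-methoxyphenoxy)benzene-1,4-diol A2.
Demethylation would give the tetraol A3, and six-fold bromination through the octabromoquinone A4 would give the target.
Weakest would be the anionic self-condensation that closes ring B: it has no close precedent, and bromine–lithium exchange, loss of aryloxide or oligomerisation of the α-aryloxy vinyllithium would compete, so the ring closure is left to chance.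
Next would be the six-fold bromination with oxidation on the last intermediate: the positions rest on directing effects alone, the carbon between Br and OH on each outer ring reacts last, and HBr or water can cleave the vinylogous aryl ester bonds of A4, so under- and over-brominated congeners would have to be removed at the very end.
Third, the BBr3 cleavage of the methyl ethers of the air-sensitive A2 would spend a step on late material without adding anything to the skeleton.

**Plan of the new route**
The retrosynthesis takes ring B back to its quinone and cuts both O–C(ring B) bonds of the diaryl ethers, which leads to bromanil 8 and two molecules of the tribromophenol 7; 7 goes back, by removal of one bromine and of the phenol oxygen, to 2,6-dibromophenol 1.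
Feature used: ring B carries the para pairs OH/OH (C1, C4), Br/Br (C2, C5) and OAr/OAr (C3, C6), so it is the reduced form of a 2,5-dibromo-3,6-diaryloxy-1,4-benzoquinone in which each ether carbon is the β-carbon of an O–C=C(Br)–C=O unit, the pattern that two-fold addition–elimination on a tetrahaloquinone gives.
No ring is built: the outer rings are completed first (three bromines, the two oxygens told apart by a C–H borylation), ring B is bought as a quinone and becomes aromatic last, in the step that joins the three components.
The weak steps do not arise: no ring closure is needed, all eight bromines are in place before the union so nothing is brominated afterwards, and the only late deprotection is an acetal cleavage in dilute acid.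

Key step: step 4

Remark: the target is achiral and its diaryl ether bonds rotate freely, so the route has to control positions only; 1, 2 and 8 are taken to be commercial.

Step 1
Reactants: 1 2,6-dibromophenol; 2 chloromethyl methyl ether
Product: 4 1,3-dibromo-2-(methoxymethoxy)benzene, via sodium 2,6-dibromophenoxide 3 (not isolated)
Conditions: NaH (1.1 equiv), THF, 0 °C; 2 (1.2 equiv), 0 °C to rt, 2 h
Reagents that add atoms: none
Why: Williamson-type O-alkylation, in which the hindered but fully formed phenoxide 3 should attack the small, oxocarbenium-like chloromethyl ether, so that the oxygen that ends as the free outer-ring OH between two bromines is masked as a base-stable acetal from the start; no stereocentre is formed.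

Step 2
Reactants: 4 1,3-dibromo-2-(methoxymethoxy)benzene
Product: 6 3,5-dibromo-4-(methoxymethoxy)phenol, via arylboronic pinacol ester 5 (not isolated)
Conditions: [Ir(OMe)(cod)]2 (1.5 mol%), 4,4'-di-tert-butyl-2,2'-bipyridine (3 mol%), B2pin2 (1.0 equiv), THF, 80 °C, 16 h; then aq NaOH, H2O2 (30%), 0 °C to rt, 1 h
Reagents that add atoms: hydrogen peroxide, OO; bis(pinacolato)diboron, CC1(C)OB(OC1(C)C)B1OC(C)(C)C(C)(C)O1 (its boryl group is held by 5 only)
Why: Iridium-catalysed aromatic C–H borylation under steric control, which should take the only C–H without an ortho substituent (C5, para to the acetal oxygen) and leave the C–Br bonds alone, followed by oxidation of the C–B bond with aryl migration from boron to oxygen, so that the second oxygen enters already differentiated from the first; no stereocentre is formed.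

Step 3
Reactants: 6 3,5-dibromo-4-(methoxymethoxy)phenol
Product: 7 2,3,5-tribromo-4-(methoxymethoxy)phenol
Conditions: NBS (1.0 equiv), MeCN, −10 °C to rt, dark, 3 h
Reagents that add atoms: N-bromosuccinimide, O=C1CCC(=O)N1Br
Why: Phenol-directed electrophilic aromatic bromination, in which the para position is blocked and the two ortho carbons are equivalent, so that one equivalent of NBS can give only one monobromide, the new bromine slows a second substitution, and the neutral by-product spares the acetal; no stereocentre is formed.

Step 4
Reactants: 7 2,3,5-tribromo-4-(methoxymethoxy)phenol (two molecules per product); 8 2,3,5,6-tetrabromocyclohexa-2,5-diene-1,4-dione (bromanil)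
Product: 12 2,5-dibromo-3,6-bis[2,3,5-tribromo-4-(methoxymethoxy)phenoxy]benzene-1,4-diol, via sodium aryloxide 9 (not isolated), via monoaryloxy tribromoquinone 10 (not isolated), via diaryloxy dibromoquinone 11 (not isolated)
Conditions: 7 (2.05 equiv), NaH (2.05 equiv), THF, 0 °C; added over 1 h to 8 (1.0 equiv), THF, −40 °C to rt, dark, N2; then aq Na2S2O4 (pH 7 buffer), EtOAc, rt, N2
Reagents that add atoms: none
Why: Two-fold addition–elimination (nucleophilic vinylic substitution) on a tetrahalo-1,4-benzoquinone, the classical reaction by which chloranil and bromanil take up two aryloxides to give 2,5-diaryloxy-3,6-dihaloquinones: aryloxide 9 adds to a C(Br) carbon of 8 that is β to a carbonyl, the α-bromo enolate expels bromide to give 10, and a second 9 repeats the sequence to give 11, so that three components are joined and both diaryl ether bonds are made with all eight bromines already in place. No ring is closed and no stereocentre is formed; ring B enters as the bought quinone and becomes aromatic only in the dithionite work-up, which also takes the hydrolysis-prone vinylogous aryl ester units of 11 out of play. The step needs the second aryloxy group para to the first and a stop after two substitutions: in 10 the aryloxy oxygen at C6 donates through C6=C5 into the C4 carbonyl, so the only carbon still activated is C3, β to the untouched C1 carbonyl and para to C6, and in 11 both carbonyls are tied up in vinylogous esters, which with exact stoichiometry and addition of 9 to 8 should hold back a third substitution. O-attack and a polar rather than an electron-transfer course are expected because 9 is a weakly basic aryloxide made electron-poor by three bromines, with its para carbon blocked by the acetal oxygen and its free ortho carbon flanked by bromine.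

Step 5
Reactants: 12 2,5-dibromo-3,6-bis[2,3,5-tribromo-4-(methoxymethoxy)phenoxy]benzene-1,4-diol
Product: 13 2,5-dibromo-3,6-bis(2,3,5-tribromo-4-hydroxyphenoxy)benzene-1,4-diol
Conditions: HCl (1.25 M in MeOH, excess), degassed THF/MeOH 1:1, 40 °C, N2, 6 h
Reagents that add atoms: none
Why: Acid-catalysed acetal methanolysis, in which the protonated methoxymethyl ether should lose the electron-poor phenol as a good leaving group and the oxocarbenium ion is trapped by MeOH, while diaryl ethers, aryl bromides and the hydroquinone are inert to dilute acid and exclusion of air prevents reoxidation of ring B; no stereocentre is involved.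

**Compound list**
1 | 2,6-dibromophenol | Oc1c(Br)cccc1Br | starting material
2 | chloromethyl methyl ether | COCCl | starting material
3 | sodium 2,6-dibromophenoxide | [Na+].[O-]c1c(Br)cccc1Br | intermediate
4 | 1,3-dibromo-2-(methoxymethoxy)benzene | COCOc1c(Br)cccc1Br | intermediate
5 | 2-[3,5-dibromo-4-(methoxymethoxy)phenyl]-4,4,5,5-tetramethyl-1,3,2-dioxaborolane | COCOc1c(Br)cc(cc1Br)B1OC(C)(C)C(C)(C)O1 | intermediate
6 | 3,5-dibromo-4-(methoxymethoxy)phenol | COCOc1c(Br)cc(O)cc1Br | intermediate
7 | 2,3,5-tribromo-4-(methoxymethoxy)phenol | COCOc1c(Br)cc(O)c(Br)c1Br | intermediate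
8 | 2,3,5,6-tetrabromocyclohexa-2,5-diene-1,4-dione (bromanil) | O=C1C(Br)=C(Br)C(=O)C(Br)=C1Br | starting material
9 | sodium 2,3,5-tribromo-4-(methoxymethoxy)phenoxide | [Na+].[O-]c1cc(Br)c(OCOC)c(Br)c1Br | intermediate
10 | 2,3,5-tribromo-6-[2,3,5-tribromo-4-(methoxymethoxy)phenoxy]cyclohexa-2,5-diene-1,4-dione | O=C1C(Br)=C(Br)C(=O)C(Oc2cc(Br)c(OCOC)c(Br)c2Br)=C1Br | intermediate
11 | 2,5-dibromo-3,6-bis[2,3,5-tribromo-4-(methoxymethoxy)phenoxy]cyclohexa-2,5-diene-1,4-dione | O=C1C(Br)=C(Oc2cc(Br)c(OCOC)c(Br)c2Br)C(=O)C(Br)=C1Oc1cc(Br)c(OCOC)c(Br)c1Br | intermediate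
12 | 2,5-dibromo-3,6-bis[2,3,5-tribromo-4-(methoxymethoxy)phenoxy]benzene-1,4-diol | Oc1c(Br)c(Oc2cc(Br)c(OCOC)c(Br)c2Br)c(O)c(Br)c1Oc1cc(Br)c(OCOC)c(Br)c1Br | intermediate
13 | 2,5-dibromo-3,6-bis(2,3,5-tribromo-4-hydroxyphenoxy)benzene-1,4-diol (achiral) | Oc1c(Br)cc(Oc2c(O)c(Br)c(Oc3cc(Br)c(O)c(Br)c3Br)c(O)c2Br)c(Br)c1Br | target

Total step count: 5. Longest linear sequence: 5 steps (1 → 4 → 6 → 7 → 12 → 13; 8 enters in step 4).

**Steps most likely to fail**

Step 4. What may go wrong: electron transfer from aryloxide 9 to the strongly oxidising 8, a stall at 10 because 9 is hindered and weakly basic, a third substitution, or hydrolysis of the vinylogous aryl ester bonds of 11 before reduction. Fallback: the quinone is given up and both ether bonds are made by nucleophilic aromatic substitution of fluoride on a benzene ring that is no oxidant. It sets out from 7. With K2CO3 in DMF at 90 °C, two molecules of 7 should displace two para-related fluorides of commercial 1,4-dibromo-2,3,5,6-tetrafluorobenzene F1 to give 1,4-dibromo-2,5-difluoro-3,6-bis[2,3,5-tribromo-4-(methoxymethoxy)phenoxy]benzene F2; the second aryloxide should enter para to the first because that carbon alone has no para fluorine. NaOMe in DMSO at 90 °C should then replace the two remaining fluorides to give 1,4-dibromo-2,5-dimethoxy-3,6-bis[2,3,5-tribromo-4-(methoxymethoxy)phenoxy]benzene F3. BBr3 in CH2Cl2 (−78 °C to rt) should cleave both methyl ethers and both methoxymethyl ethers, and the fallback comes back to the route at 13.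

Step 3. What may go wrong: a second bromination at the other ortho carbon, or incomplete conversion, leaving di- and tetrabromo phenols that are hard to separate from 7. Fallback: the bromine is placed by a stoichiometric directed metalation, which can occur only once. It sets out from 6. Et2NCOCl and NaH in THF should give 3,5-dibromo-4-(methoxymethoxy)phenyl diethylcarbamate F4. The mixed magnesium amide TMPMgCl·LiCl (1.1 equiv, THF, −20 °C), which tolerates aryl bromides, should magnesiate the C–H between the carbamate and a bromine, and 1,2-dibromotetrachloroethane should give 2,3,5-tribromo-4-(methoxymethoxy)phenyl diethylcarbamate F5. NaOH in MeOH/THF at 60 °C should cleave the carbamate, and the fallback comes back to the route at 7.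

Step 2. What may go wrong: slow or incomplete borylation of the electron-poor ring, competing activation of a C–Br bond, or loss of the acetal during the oxidative work-up. Fallback: the phenol oxygen is brought in by a Baeyer–Villiger oxidation in place of the C–H borylation. It sets out from 2, which with K2CO3 in acetone should protect commercial 3,5-dibromo-4-hydroxybenzaldehyde F6 as 3,5-dibromo-4-(methoxymethoxy)benzaldehyde F7. mCPBA in CH2Cl2 (NaHCO3 buffer) should give, by aryl migration, 3,5-dibromo-4-(methoxymethoxy)phenyl formate F8. K2CO3 in MeOH should cleave the formate, and the fallback comes back to the route at 6.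

**Further compounds**
F1 | step 4 | 1,4-dibromo-2,3,5,6-tetrafluorobenzene | Fc1c(F)c(Br)c(F)c(F)c1Br
F2 | step 4 | 1,4-dibromo-2,5-difluoro-3,6-bis[2,3,5-tribromo-4-(methoxymethoxy)phenoxy]benzene | COCOc1c(Br)cc(Oc2c(Br)c(F)c(Oc3cc(Br)c(OCOC)c(Br)c3Br)c(Br)c2F)c(Br)c1Br
F3 | step 4 | 1,4-dibromo-2,5-dimethoxy-3,6-bis[2,3,5-tribromo-4-(methoxymethoxy)phenoxy]benzene | COCOc1c(Br)cc(Oc2c(Br)c(OC)c(Oc3cc(Br)c(OCOC)c(Br)c3Br)c(Br)c2OC)c(Br)c1Br
F4 | step 3 | 3,5-dibromo-4-(methoxymethoxy)phenyl diethylcarbamate | CCN(CC)C(=O)Oc1cc(Br)c(OCOC)c(Br)c1
F5 | step 3 | 2,3,5-tribromo-4-(methoxymethoxy)phenyl diethylcarbamate | CCN(CC)C(=O)Oc1cc(Br)c(OCOC)c(Br)c1Br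
F6 | step 2 | 3,5-dibromo-4-hydroxybenzaldehyde | O=Cc1cc(Br)c(O)c(Br)c1
F7 | step 2 | 3,5-dibromo-4-(methoxymethoxy)benzaldehyde | COCOc1c(Br)cc(C=O)cc1Br
F8 | step 2 | 3,5-dibromo-4-(methoxymethoxy)phenyl formate | COCOc1c(Br)cc(OC=O)cc1Br
A1 | direct plan | ethyl (E)-3-(2-bromo-4-methoxyphenoxy)acrylate | CCOC(=O)/C=C/Oc1ccc(OC)cc1Br
A2 | direct plan | 2,5-bis(2-bromo-4-methoxyphenoxy)benzene-1,4-diol | Oc1cc(Oc2ccc(OC)cc2Br)c(O)cc1Oc1ccc(OC)cc1Br
A3 | direct plan | 2,5-bis(2-bromo-4-hydroxyphenoxy)benzene-1,4-diol | Oc1cc(Oc2ccc(O)cc2Br)c(O)cc1Oc1ccc(O)cc1Br
A4 | direct plan | 2,5-dibromo-3,6-bis(2,3,5-tribromo-4-hydroxyphenoxy)cyclohexa-2,5-diene-1,4-dione | O=C1C(Br)=C(Oc2cc(Br)c(O)c(Br)c2Br)C(=O)C(Br)=C1Oc1cc(Br)c(O)c(Br)c1Br
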